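The cyclohexenone ring (C1 ketone, C2 carrying the hydroxymethyl carbon C7, C3 to C6) is disconnected at its trisubstituted C2=C3 enone alkene. Ring-closing metathesis of an acyclic dienone joins a C3 vinyl group to the α-methylene group of the C1 ketone, forming this double bond and the six-membered ring in one operation with loss of ethylene. The precursor carries the complete C4–C5–C6 stereotriad from L-arabinose (sugar C2 and C4 become C4 and C6; C5 is set by convex-face hydrogenation of a 3-C-isopropylidene furanose acetonide) and three different ethers (C4 PMB, C6 triethylsilyl, C7 TBDPS), so both esters can be introduced one after the other.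

Key step: step 16

Remark: locants C1–C7 are those of the target ring defined above, furanose intermediates carry sugar locants, and 2, 9 and 20 are handled as epimer mixtures at the one centre left open in their SMILES; TBDPS = tert-butyldiphenylsilyl, TBS = tert-butyldimethylsilyl, TES = triethylsilyl, PMB = 4-methoxybenzyl.

Step 1
Reactants: 1 L-arabinose
Product: 2 5-O-TBDPS-L-arabinofuranose (anomer mixture)
Conditions: t-BuPh2SiCl, imidazole, DMF, 0 °C to rt
Reagents that add atoms: tert-butyl(chloro)diphenylsilane, CC(C)(C)[Si](Cl)(c1ccccc1)c1ccccc1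
Why: Selective O-silylation of the only primary hydroxyl, which exists in the furanose tautomer, should drain the mutarotating sugar into the 5-O-silyl furanose, which can no longer close to a pyranose, and no carbon stereocentre is touched.

Step 2
Reactants: 2 5-O-TBDPS-L-arabinofuranose
Product: 3 5-O-TBDPS-1,2-O-isopropylidene-β-L-arabinofuranose
Conditions: 2,2-dimethoxypropane, p-TsOH·H2O (cat.), acetone, rt
Reagents that add atoms: 2,2-dimethoxypropane, COC(C)(C)OC
Why: Acid-catalysed acetalisation should take the only cis-vicinal diol of the furanose (O1/O2 of the β-anomer, reached by anomerisation), which fixes C1 in the cis-fused dioxolane and leaves O3–H as the single free hydroxyl.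

Step 3
Reactants: 3 5-O-TBDPS-1,2-O-isopropylidene-β-L-arabinofuranose
Product: 4 5-O-TBDPS-1,2-O-isopropylidene-β-L-threo-pentofuranos-3-ulose
Conditions: Dess–Martin periodinane, CH2Cl2, rt
Reagents that add atoms: none
Why: Dess–Martin oxidation of the isolated secondary alcohol is non-basic and should give the ketone without epimerising the flanking C2 and C4 centres.

Step 4
Reactants: 4 5-O-TBDPS-1,2-O-isopropylidene-β-L-threo-pentofuranos-3-ulose; 5 isopropyltriphenylphosphonium iodide
Product: 7 5-O-TBDPS-3-deoxy-1,2-O-isopropylidene-3-C-(propan-2-ylidene)-β-L-threo-pentofuranose, via triphenyl(propan-2-ylidene)phosphorane 6 (not isolated)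
Conditions: 5, n-BuLi, THF, 0 °C; then 4, −78 °C to rt
Reagents that add atoms: none
Why: Wittig olefination of the ketone with the non-stabilised isopropylidene ylide should give the tetrasubstituted exocyclic alkene, low-temperature addition limiting enolisation of the α-alkoxy ketone, and the new alkene carries no stereochemistry.

Step 5
Reactants: 7 5-O-TBDPS-3-deoxy-1,2-O-isopropylidene-3-C-(propan-2-ylidene)-β-L-threo-pentofuranose
Product: 8 5-O-TBDPS-3-deoxy-1,2-O-isopropylidene-3-C-(propan-2-yl)-β-L-lyxofuranose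
Conditions: H2 (4 bar), 10% Pd/C, EtOAc, rt
Reagents that add atoms: none
Why: Heterogeneous syn-hydrogenation should deliver hydrogen to the convex face of the cis-fused furanose–dioxolane bicycle, the face anti to both the acetonide and the C4 silyloxymethyl arm, which sets sugar C3 (future C5) with the isopropyl group cis to O2 and C5 (L-lyxo).

Step 6
Reactants: 8 5-O-TBDPS-3-deoxy-1,2-O-isopropylidene-3-C-(propan-2-yl)-β-L-lyxofuranose
Product: 9 5-O-TBDPS-3-deoxy-3-C-(propan-2-yl)-L-lyxofuranose (anomer mixture)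
Conditions: CF3CO2H/H2O (9:1), 0 °C to rt
Reagents that add atoms: none
Why: Aqueous acid hydrolysis of the 1,2-ketal should free the lactol and O2–H while the acid-robust primary TBDPS ether stays, and only the anomeric centre becomes a mixture, which is lost in the next step.

Step 7
Reactants: 9 5-O-TBDPS-3-deoxy-3-C-(propan-2-yl)-L-lyxofuranose
Product: 11 (2R,3S,4S)-3-(propan-2-yl)hex-5-ene-1,2,4-triol, via ene-diol silyl ether 10 (not isolated)
Conditions: Ph3PCH3Br, KOt-Bu, THF, 0 to 45 °C; then MeOH, Bu4NF, rt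
Reagents that add atoms: methyltriphenylphosphonium bromide, C[P+](c1ccccc1)(c1ccccc1)c1ccccc1.[Br-]
Why: Wittig methylenation of the open-chain aldehyde tautomer of the lactol with excess ylide should install the C3 vinyl group and release the former ring oxygen as the future C6 hydroxyl, and fluoride desilylation in the same flask converges any silyl-migrated material on one triol without forming a stereocentre.

Step 8
Reactants: 11 (2R,3S,4S)-3-(propan-2-yl)hex-5-ene-1,2,4-triol
Product: 12 (3S,4S)-4-[(4R)-2,2-dimethyl-1,3-dioxolan-4-yl]-5-methylhex-1-en-3-ol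
Conditions: 2,2-dimethoxypropane, pyridinium p-toluenesulfonate (cat.), CH2Cl2, 0 °C to rt
Reagents that add atoms: 2,2-dimethoxypropane, COC(C)(C)OC
Why: Thermodynamically controlled acetonide formation should select the terminal 1,2-diol (dioxolane) over the anti-1,3-diol, whose dioxane would need an axial substituent, so only the allylic hydroxyl (future C4–OH) stays free.

Step 9
Reactants: 12 (3S,4S)-4-[(4R)-2,2-dimethyl-1,3-dioxolan-4-yl]-5-methylhex-1-en-3-ol
Product: 13 (4R)-4-{(3S,4S)-4-[(4-methoxyphenyl)methoxy]-2-methylhex-5-en-3-yl}-2,2-dimethyl-1,3-dioxolane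
Conditions: NaH, 4-MeOC6H4CH2Cl, Bu4NI (cat.), DMF, 0 °C to rt
Reagents that add atoms: 4-methoxybenzyl chloride, COc1ccc(CCl)cc1
Why: Williamson etherification of the sodium alkoxide should give the PMB ether with retention, because the carbinol C–O bond is not broken.

Step 10
Reactants: 13 (4R)-4-{(3S,4S)-4-[(4-methoxyphenyl)methoxy]-2-methylhex-5-en-3-yl}-2,2-dimethyl-1,3-dioxolane
Product: 14 (2R,3R,4S)-4-[(4-methoxyphenyl)methoxy]-3-(propan-2-yl)hex-5-ene-1,2-diol
Conditions: AcOH/H2O (4:1), 40 °C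
Reagents that add atoms: none
Why: Mild aqueous acid hydrolysis should cleave the terminal acetonide while the PMB ether and the alkene are stable.

Step 11
Reactants: 14 (2R,3R,4S)-4-[(4-methoxyphenyl)methoxy]-3-(propan-2-yl)hex-5-ene-1,2-diol
Product: 15 (3S,4S,5R)-3-[(4-methoxyphenyl)methoxy]-4-(propan-2-yl)-5,6-bis[(triethylsilyl)oxy]hex-1-ene
Conditions: Et3SiCl, imidazole, 4-(dimethylamino)pyridine (cat.), DMF, 0 °C to rt
Reagents that add atoms: chlorotriethylsilane, CC[Si](Cl)(CC)CC
Why: Exhaustive O-silylation should protect both hydroxyls, since the triethylsilyl group is small enough for the hindered secondary alcohol.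

Step 12
Reactants: 15 (3S,4S,5R)-3-[(4-methoxyphenyl)methoxy]-4-(propan-2-yl)-5,6-bis[(triethylsilyl)oxy]hex-1-ene
Product: 16 (2R,3S,4S)-4-[(4-methoxyphenyl)methoxy]-3-(propan-2-yl)-2-[(triethylsilyl)oxy]hex-5-enal
Conditions: (COCl)2, DMSO, CH2Cl2, −78 to −30 °C; then Et3N, −78 to 0 °C
Reagents that add atoms: none
Why: Under Swern conditions the primary triethylsilyl ether should be converted directly into the alkoxysulfonium salt and then the aldehyde while the more hindered secondary triethylsilyl ether stays (selective oxidative desilylation), and cold amine treatment protects the α-silyloxy stereocentre.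

Step 13
Reactants: 17 2-bromoprop-2-en-1-ol
Product: 18 [(2-bromoprop-2-en-1-yl)oxy](tert-butyl)diphenylsilane
Conditions: t-BuPh2SiCl, imidazole, CH2Cl2, 0 °C to rt
Reagents that add atoms: tert-butyl(chloro)diphenylsilane, CC(C)(C)[Si](Cl)(c1ccccc1)c1ccccc1
Why: Routine O-silylation of a primary allylic alcohol should give the robust TBDPS ether that later outlasts removal of the C6 triethylsilyl group.

Step 14
Reactants: 16 (2R,3S,4S)-4-[(4-methoxyphenyl)methoxy]-3-(propan-2-yl)-2-[(triethylsilyl)oxy]hex-5-enal; 18 [(2-bromoprop-2-en-1-yl)oxy](tert-butyl)diphenylsilane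
Product: 20 (3RS,4R,5S,6S)-2-{[(tert-butyldiphenylsilyl)oxy]methyl}-6-[(4-methoxyphenyl)methoxy]-5-(propan-2-yl)-4-[(triethylsilyl)oxy]octa-1,7-dien-3-ol, via 2-lithioallyl silyl ether 19 (not isolated)
Conditions: 18, t-BuLi, Et2O, −78 °C; then 16, −78 °C; sat. aq. NH4Cl at −78 °C
Reagents that add atoms: none
Why: Bromine–lithium exchange gives the α-substituted vinyllithium, whose 1,2-addition to the aldehyde should outrun enolisation at −78 °C; the new carbinol centre forms unselectively and is erased in step 15, and the cold quench prevents 1,2-silyl migration.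

Step 15
Reactants: 20 (3RS,4R,5S,6S)-2-{[(tert-butyldiphenylsilyl)oxy]methyl}-6-[(4-methoxyphenyl)methoxy]-5-(propan-2-yl)-4-[(triethylsilyl)oxy]octa-1,7-dien-3-ol
Product: 21 (4R,5S,6S)-2-{[(tert-butyldiphenylsilyl)oxy]methyl}-6-[(4-methoxyphenyl)methoxy]-5-(propan-2-yl)-4-[(triethylsilyl)oxy]octa-1,7-dien-3-one
Conditions: Dess–Martin periodinane, pyridine, CH2Cl2, 0 °C to rt
Reagents that add atoms: none
Why: Buffered Dess–Martin oxidation of the allylic alcohol should give the α-methylene ketone without epimerising the adjacent silyloxy centre or cleaving the silyl and PMB ethers.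

Step 16
Reactants: 21 (4R,5S,6S)-2-{[(tert-butyldiphenylsilyl)oxy]methyl}-6-[(4-methoxyphenyl)methoxy]-5-(propan-2-yl)-4-[(triethylsilyl)oxy]octa-1,7-dien-3-one
Product: 22 (4S,5S,6R)-2-{[(tert-butyldiphenylsilyl)oxy]methyl}-4-[(4-methoxyphenyl)methoxy]-5-(propan-2-yl)-6-[(triethylsilyl)oxy]cyclohex-2-en-1-one
Conditions: second-generation Grubbs catalyst (H2IMes)(PCy3)Cl2Ru=CHPh (5–10 mol %), degassed toluene (5 mM), 80 °C
Reagents that add atoms: none
Why: The ruthenium benzylidene should first exchange with the monosubstituted, electron-neutral C3 vinyl group, and the resulting alkylidene adds intramolecularly to the 1,1-disubstituted enone alkene in a [2+2] step to give a ruthenacyclobutane that cycloreverts to the C2=C3 bond and a ruthenium methylidene, which leaves as ethylene in the next turnover. The closest known reaction type is ring-closing olefin metathesis of sugar-derived 1,7-dienes to cyclohexenes and of α-methylene ketones to 2-substituted cyclohex-2-enones. The one ring closed is the six-membered carbocycle C1–C6, formed by intramolecular metathesis in which both alkene carbons C2 and C3 become ring atoms and the C2=C3 double bond is the ring-closing bond. No stereocentre is created, and C4, C5 and C6 are not touched because the conditions are neutral. The step needs initiation at the vinyl group and not at the hindered, electron-poor enone alkene, and cyclisation in preference to intermolecular cross-metathesis, which the steric and electronic difference between the two alkenes, high dilution, the unstrained ring size and the irreversible escape of ethylene at 80 °C should secure. All three oxygen functions are capped (PMB, TES, TBDPS), so no free hydroxyl can bind or degrade the catalyst.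

Step 17
Reactants: 22 (4S,5S,6R)-2-{[(tert-butyldiphenylsilyl)oxy]methyl}-4-[(4-methoxyphenyl)methoxy]-5-(propan-2-yl)-6-[(triethylsilyl)oxy]cyclohex-2-en-1-one
Product: 23 (4S,5R,6R)-2-{[(tert-butyldiphenylsilyl)oxy]methyl}-6-hydroxy-4-[(4-methoxyphenyl)methoxy]-5-(propan-2-yl)cyclohex-2-en-1-one
Conditions: HF·pyridine, pyridine, THF, 0 °C
Reagents that add atoms: none
Why: Buffered HF should cleave the secondary triethylsilyl ether far faster than the TBDPS ether (selective desilylation by silyl-group lability) and leaves PMB, the enone and the C6 configuration untouched, the descriptor at C5 changing only through substituent priorities.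

Step 18
Reactants: 24 [(tert-butyldimethylsilyl)oxy]acetaldehyde; 25 ethyl 2-(triphenylphosphoranylidene)propanoate
Product: 26 ethyl (2E)-4-[(tert-butyldimethylsilyl)oxy]-2-methylbut-2-enoate
Conditions: CH2Cl2, rt
Reagents that add atoms: none
Why: Wittig reaction of a stabilised α-methyl ylide with an unhindered aldehyde should give the (E)-trisubstituted enoate through the thermodynamically favoured oxaphosphetane.

Step 19
Reactants: 26 ethyl (2E)-4-[(tert-butyldimethylsilyl)oxy]-2-methylbut-2-enoate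
Product: 27 (2E)-4-[(tert-butyldimethylsilyl)oxy]-2-methylbut-2-enoic acid
Conditions: LiOH·H2O, THF/H2O (3:1), rt; then 1 M HCl to pH 3, 0 °C
Reagents that add atoms: lithium hydroxide, [Li+].[OH-]
Why: Saponification of the ethyl ester at room temperature should leave the primary TBS ether and the alkene geometry intact.

Step 20
Reactants: 23 (4S,5R,6R)-2-{[(tert-butyldiphenylsilyl)oxy]methyl}-6-hydroxy-4-[(4-methoxyphenyl)methoxy]-5-(propan-2-yl)cyclohex-2-en-1-one; 27 (2E)-4-[(tert-butyldimethylsilyl)oxy]-2-methylbut-2-enoic acid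
Product: 28 (1R,5S,6S)-3-{[(tert-butyldiphenylsilyl)oxy]methyl}-5-[(4-methoxyphenyl)methoxy]-2-oxo-6-(propan-2-yl)cyclohex-3-en-1-yl (2E)-4-[(tert-butyldimethylsilyl)oxy]-2-methylbut-2-enoate
Conditions: N,N′-dicyclohexylcarbodiimide, 4-(dimethylamino)pyridine (cat.), CH2Cl2, 0 °C to rt
Reagents that add atoms: none
Why: Steglich esterification acylates the C6 hydroxyl through the acylpyridinium ion without breaking the C6–O bond, so configuration is retained, and C6 is in any case the equatorial epimer trans to the isopropyl group.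

Step 21
Reactants: 28 (1R,5S,6S)-3-{[(tert-butyldiphenylsilyl)oxy]methyl}-5-[(4-methoxyphenyl)methoxy]-2-oxo-6-(propan-2-yl)cyclohex-3-en-1-yl (2E)-4-[(tert-butyldimethylsilyl)oxy]-2-methylbut-2-enoate
Product: 29 (1R,5S,6S)-3-{[(tert-butyldiphenylsilyl)oxy]methyl}-5-hydroxy-2-oxo-6-(propan-2-yl)cyclohex-3-en-1-yl (2E)-4-[(tert-butyldimethylsilyl)oxy]-2-methylbut-2-enoate
Conditions: DDQ, CH2Cl2/pH 7 phosphate buffer (10:1), 0 °C to rt
Reagents that add atoms: none
Why: Oxidative cleavage of the electron-rich PMB ether by DDQ (hydride abstraction, then hydrolysis of the oxocarbenium ion) should free C4–OH while the silyl ethers, the ester and the electron-poor enone are inert.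

Step 22
Reactants: 29 (1R,5S,6S)-3-{[(tert-butyldiphenylsilyl)oxy]methyl}-5-hydroxy-2-oxo-6-(propan-2-yl)cyclohex-3-en-1-yl (2E)-4-[(tert-butyldimethylsilyl)oxy]-2-methylbut-2-enoate
Product: 30 (1R,5S,6S)-3-{[(tert-butyldiphenylsilyl)oxy]methyl}-2-oxo-5-(propanoyloxy)-6-(propan-2-yl)cyclohex-3-en-1-yl (2E)-4-[(tert-butyldimethylsilyl)oxy]-2-methylbut-2-enoate
Conditions: (EtCO)2O, pyridine, 4-(dimethylamino)pyridine (cat.), CH2Cl2, 0 °C to rt
Reagents that add atoms: propanoic anhydride, CCC(=O)OC(=O)CC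
Why: Nucleophile-catalysed acylation of the secondary allylic alcohol should give the propanoate with retention, and acyl migration from C6 is excluded by the trans-1,3 relationship of the two oxygens.

Step 23
Reactants: 30 (1R,5S,6S)-3-{[(tert-butyldiphenylsilyl)oxy]methyl}-2-oxo-5-(propanoyloxy)-6-(propan-2-yl)cyclohex-3-en-1-yl (2E)-4-[(tert-butyldimethylsilyl)oxy]-2-methylbut-2-enoate
Product: 31 (1R,5S,6S)-3-(hydroxymethyl)-2-oxo-5-(propanoyloxy)-6-(propan-2-yl)cyclohex-3-en-1-yl (2E)-4-hydroxy-2-methylbut-2-enoate (CNP0285949.1)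
Conditions: HF·pyridine, pyridine, THF, 0 °C to rt
Reagents that add atoms: none
Why: Fluoride desilylation under buffered acidic conditions should cleave both primary allylic silyl ethers and spare the two esters and the γ-acyloxy enone, which basic fluoride could attack by acyl migration or elimination.

Compound list
1 | L-arabinose | O=C[C@H](O)[C@@H](O)[C@@H](O)CO | starting material
2 | 5-O-(tert-butyldiphenylsilyl)-L-arabinofuranose (anomer mixture) | OC1[C@H](O)[C@@H](O)[C@@H](O1)CO[Si](c1ccccc1)(c1ccccc1)C(C)(C)C | intermediate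
3 | 5-O-(tert-butyldiphenylsilyl)-1,2-O-isopropylidene-β-L-arabinofuranose | CC1(C)O[C@@H]2[C@H](O1)[C@@H](O)[C@@H](O2)CO[Si](c1ccccc1)(c1ccccc1)C(C)(C)C | intermediate
4 | 5-O-(tert-butyldiphenylsilyl)-1,2-O-isopropylidene-β-L-threo-pentofuranos-3-ulose | CC1(C)O[C@@H]2[C@H](O1)C(=O)[C@@H](O2)CO[Si](c1ccccc1)(c1ccccc1)C(C)(C)C | intermediate
5 | isopropyltriphenylphosphonium iodide | CC(C)[P+](c1ccccc1)(c1ccccc1)c1ccccc1.[I-] | starting material
6 | triphenyl(propan-2-ylidene)phosphorane | CC(C)=P(c1ccccc1)(c1ccccc1)c1ccccc1 | intermediate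
7 | 5-O-(tert-butyldiphenylsilyl)-3-deoxy-1,2-O-isopropylidene-3-C-(propan-2-ylidene)-β-L-threo-pentofuranose | CC1(C)O[C@@H]2[C@H](O1)C(=C(C)C)[C@@H](O2)CO[Si](c1ccccc1)(c1ccccc1)C(C)(C)C | intermediate
8 | 5-O-(tert-butyldiphenylsilyl)-3-deoxy-1,2-O-isopropylidene-3-C-(propan-2-yl)-β-L-lyxofuranose | CC1(C)O[C@@H]2[C@H](O1)[C@H](C(C)C)[C@@H](O2)CO[Si](c1ccccc1)(c1ccccc1)C(C)(C)C | intermediate
9 | 5-O-(tert-butyldiphenylsilyl)-3-deoxy-3-C-(propan-2-yl)-L-lyxofuranose (anomer mixture) | OC1[C@H](O)[C@H](C(C)C)[C@@H](O1)CO[Si](c1ccccc1)(c1ccccc1)C(C)(C)C | intermediate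
10 | (2R,3S,4S)-1-[(tert-butyldiphenylsilyl)oxy]-3-(propan-2-yl)hex-5-ene-2,4-diol | C=C[C@H](O)[C@H](C(C)C)[C@@H](O)CO[Si](c1ccccc1)(c1ccccc1)C(C)(C)C | intermediate
11 | (2R,3S,4S)-3-(propan-2-yl)hex-5-ene-1,2,4-triol | C=C[C@H](O)[C@H](C(C)C)[C@@H](O)CO | intermediate
12 | (3S,4S)-4-[(4R)-2,2-dimethyl-1,3-dioxolan-4-yl]-5-methylhex-1-en-3-ol | C=C[C@H](O)[C@H](C(C)C)[C@@H]1COC(C)(C)O1 | intermediate
13 | (4R)-4-{(3S,4S)-4-[(4-methoxyphenyl)methoxy]-2-methylhex-5-en-3-yl}-2,2-dimethyl-1,3-dioxolane | C=C[C@H](OCc1ccc(OC)cc1)[C@H](C(C)C)[C@@H]1COC(C)(C)O1 | intermediate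
14 | (2R,3R,4S)-4-[(4-methoxyphenyl)methoxy]-3-(propan-2-yl)hex-5-ene-1,2-diol | C=C[C@H](OCc1ccc(OC)cc1)[C@H](C(C)C)[C@@H](O)CO | intermediate
15 | (3S,4S,5R)-3-[(4-methoxyphenyl)methoxy]-4-(propan-2-yl)-5,6-bis[(triethylsilyl)oxy]hex-1-ene | C=C[C@H](OCc1ccc(OC)cc1)[C@H](C(C)C)[C@@H](O[Si](CC)(CC)CC)CO[Si](CC)(CC)CC | intermediate
16 | (2R,3S,4S)-4-[(4-methoxyphenyl)methoxy]-3-(propan-2-yl)-2-[(triethylsilyl)oxy]hex-5-enal | C=C[C@H](OCc1ccc(OC)cc1)[C@H](C(C)C)[C@@H](O[Si](CC)(CC)CC)C=O | intermediate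
17 | 2-bromoprop-2-en-1-ol (2-bromoallyl alcohol) | OCC(Br)=C | starting material
18 | [(2-bromoprop-2-en-1-yl)oxy](tert-butyl)diphenylsilane | C=C(Br)CO[Si](c1ccccc1)(c1ccccc1)C(C)(C)C | intermediate
19 | {3-[(tert-butyldiphenylsilyl)oxy]prop-1-en-2-yl}lithium | [Li]C(=C)CO[Si](c1ccccc1)(c1ccccc1)C(C)(C)C | intermediate
20 | (3RS,4R,5S,6S)-2-{[(tert-butyldiphenylsilyl)oxy]methyl}-6-[(4-methoxyphenyl)methoxy]-5-(propan-2-yl)-4-[(triethylsilyl)oxy]octa-1,7-dien-3-ol | C=C[C@H](OCc1ccc(OC)cc1)[C@H](C(C)C)[C@@H](O[Si](CC)(CC)CC)C(O)C(=C)CO[Si](c1ccccc1)(c1ccccc1)C(C)(C)C | intermediate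
21 | (4R,5S,6S)-2-{[(tert-butyldiphenylsilyl)oxy]methyl}-6-[(4-methoxyphenyl)methoxy]-5-(propan-2-yl)-4-[(triethylsilyl)oxy]octa-1,7-dien-3-one | C=C[C@H](OCc1ccc(OC)cc1)[C@H](C(C)C)[C@@H](O[Si](CC)(CC)CC)C(=O)C(=C)CO[Si](c1ccccc1)(c1ccccc1)C(C)(C)C | intermediate
22 | (4S,5S,6R)-2-{[(tert-butyldiphenylsilyl)oxy]methyl}-4-[(4-methoxyphenyl)methoxy]-5-(propan-2-yl)-6-[(triethylsilyl)oxy]cyclohex-2-en-1-one | COc1ccc(CO[C@H]2C=C(CO[Si](c3ccccc3)(c3ccccc3)C(C)(C)C)C(=O)[C@H](O[Si](CC)(CC)CC)[C@H]2C(C)C)cc1 | intermediate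
23 | (4S,5R,6R)-2-{[(tert-butyldiphenylsilyl)oxy]methyl}-6-hydroxy-4-[(4-methoxyphenyl)methoxy]-5-(propan-2-yl)cyclohex-2-en-1-one | COc1ccc(CO[C@H]2C=C(CO[Si](c3ccccc3)(c3ccccc3)C(C)(C)C)C(=O)[C@H](O)[C@H]2C(C)C)cc1 | intermediate
24 | [(tert-butyldimethylsilyl)oxy]acetaldehyde | CC(C)(C)[Si](C)(C)OCC=O | starting material
25 | ethyl 2-(triphenylphosphoranylidene)propanoate | CCOC(=O)C(C)=P(c1ccccc1)(c1ccccc1)c1ccccc1 | starting material
26 | ethyl (2E)-4-[(tert-butyldimethylsilyl)oxy]-2-methylbut-2-enoate | CCOC(=O)/C(C)=C/CO[Si](C)(C)C(C)(C)C | intermediate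
27 | (2E)-4-[(tert-butyldimethylsilyl)oxy]-2-methylbut-2-enoic acid | OC(=O)/C(C)=C/CO[Si](C)(C)C(C)(C)C | intermediate
28 | (1R,5S,6S)-3-{[(tert-butyldiphenylsilyl)oxy]methyl}-5-[(4-methoxyphenyl)methoxy]-2-oxo-6-(propan-2-yl)cyclohex-3-en-1-yl (2E)-4-[(tert-butyldimethylsilyl)oxy]-2-methylbut-2-enoate | COc1ccc(CO[C@H]2C=C(CO[Si](c3ccccc3)(c3ccccc3)C(C)(C)C)C(=O)[C@H](OC(=O)/C(C)=C/CO[Si](C)(C)C(C)(C)C)[C@H]2C(C)C)cc1 | intermediate
29 | (1R,5S,6S)-3-{[(tert-butyldiphenylsilyl)oxy]methyl}-5-hydroxy-2-oxo-6-(propan-2-yl)cyclohex-3-en-1-yl (2E)-4-[(tert-butyldimethylsilyl)oxy]-2-methylbut-2-enoate | O[C@H]1C=C(CO[Si](c2ccccc2)(c2ccccc2)C(C)(C)C)C(=O)[C@H](OC(=O)/C(C)=C/CO[Si](C)(C)C(C)(C)C)[C@H]1C(C)C | intermediate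
30 | (1R,5S,6S)-3-{[(tert-butyldiphenylsilyl)oxy]methyl}-2-oxo-5-(propanoyloxy)-6-(propan-2-yl)cyclohex-3-en-1-yl (2E)-4-[(tert-butyldimethylsilyl)oxy]-2-methylbut-2-enoate | CCC(=O)O[C@H]1C=C(CO[Si](c2ccccc2)(c2ccccc2)C(C)(C)C)C(=O)[C@H](OC(=O)/C(C)=C/CO[Si](C)(C)C(C)(C)C)[C@H]1C(C)C | intermediate
31 | (1R,5S,6S)-3-(hydroxymethyl)-2-oxo-5-(propanoyloxy)-6-(propan-2-yl)cyclohex-3-en-1-yl (2E)-4-hydroxy-2-methylbut-2-enoate (CNP0285949.1) | CCC(=O)O[C@H]1C=C(CO)C(=O)[C@H](OC(=O)/C(C)=C/CO)[C@H]1C(C)C | target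

Total step count: 23. Longest linear sequence: 20 steps (steps 1–12, 14–17 and 20–23, from 1 to 31); steps 13, 18 and 19 prepare the two side-chain reagents.

Steps most likely to fail

Step 16. Ring closure onto the hindered, electron-poor α-methylene ketone may be slow, so that catalyst decay and intermolecular cross-metathesis of the C3 vinyl group compete. The fallback closes the ring one oxidation level lower. It sets out from alcohol 20, whose 1,1-disubstituted alkene is an electron-neutral allylic alcohol. The same ruthenium catalyst in CH2Cl2 at 40 °C should cyclise it to the cyclohexenol (4S,5S,6R)-2-{[(tert-butyldiphenylsilyl)oxy]methyl}-4-[(4-methoxyphenyl)methoxy]-5-(propan-2-yl)-6-[(triethylsilyl)oxy]cyclohex-2-en-1-ol F1 (both C1 epimers). Dess–Martin oxidation of F1 then rejoins the route at 22.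

Step 4. The basic, hindered ylide may deprotonate the α-alkoxy ketone (enolisation, β-elimination of a ring oxygen or epimerisation at C4) instead of olefinating it. The fallback replaces olefination and hydrogenation by addition and radical deoxygenation, and sets out from 4. Addition of i-PrMgCl in the presence of anhydrous CeCl3 (THF, −78 °C) to the convex face should give the tertiary alcohol 5-O-TBDPS-1,2-O-isopropylidene-3-C-(propan-2-yl)-β-L-lyxofuranose F2. Acylation with methyl chlorooxoacetate (pyridine, 4-(dimethylamino)pyridine, CH2Cl2) gives the methyl oxalate of that alcohol F3. Radical deoxygenation (Bu3SnH, azobisisobutyronitrile, toluene, 110 °C), with hydrogen-atom transfer to the convex face of the C3 radical, should then deliver 8 directly. This rejoins the route at 8 and bypasses step 5.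

Step 7. The ring-opened aldehyde carries an α-alkoxide, which lowers its electrophilicity and allows enolisation, so conversion may be poor or C2 may epimerise. The fallback protects O2 before the olefination and sets out from 9.
- Fétizon oxidation of the lactol (Ag2CO3 on Celite, toluene, reflux) gives 5-O-TBDPS-3-deoxy-3-C-(propan-2-yl)-L-lyxono-1,4-lactone F4.
- 4-Methoxybenzyl trichloroacetimidate with La(OTf)3 (cat.) in toluene gives the 2-O-PMB lactone F5.
- Reduction with i-Bu2AlH in CH2Cl2 at −78 °C gives the 2-O-PMB lactol F6.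
- Methylenation as in step 7 gives the PMB-protected ene-ol silyl ether F7, and Bu4NF in the same flask rejoins the route at diol 14, bypassing steps 8 to 10.

Further compounds
F1 | step 16 | (4S,5S,6R)-2-{[(tert-butyldiphenylsilyl)oxy]methyl}-4-[(4-methoxyphenyl)methoxy]-5-(propan-2-yl)-6-[(triethylsilyl)oxy]cyclohex-2-en-1-ol (C1 epimers) | COc1ccc(CO[C@H]2C=C(CO[Si](c3ccccc3)(c3ccccc3)C(C)(C)C)C(O)[C@H](O[Si](CC)(CC)CC)[C@H]2C(C)C)cc1
F2 | step 4 | 5-O-(tert-butyldiphenylsilyl)-1,2-O-isopropylidene-3-C-(propan-2-yl)-β-L-lyxofuranose | CC1(C)O[C@@H]2[C@H](O1)[C@@](O)(C(C)C)[C@@H](O2)CO[Si](c1ccccc1)(c1ccccc1)C(C)(C)C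
F3 | step 4 | 5-O-(tert-butyldiphenylsilyl)-1,2-O-isopropylidene-3-O-(methoxyoxalyl)-3-C-(propan-2-yl)-β-L-lyxofuranose | CC1(C)O[C@@H]2[C@H](O1)[C@@](OC(=O)C(=O)OC)(C(C)C)[C@@H](O2)CO[Si](c1ccccc1)(c1ccccc1)C(C)(C)C
F4 | step 7 | 5-O-(tert-butyldiphenylsilyl)-3-deoxy-3-C-(propan-2-yl)-L-lyxono-1,4-lactone | O=C1[C@H](O)[C@H](C(C)C)[C@@H](O1)CO[Si](c1ccccc1)(c1ccccc1)C(C)(C)C
F5 | step 7 | 5-O-(tert-butyldiphenylsilyl)-3-deoxy-2-O-(4-methoxybenzyl)-3-C-(propan-2-yl)-L-lyxono-1,4-lactone | O=C1[C@H](OCc2ccc(OC)cc2)[C@H](C(C)C)[C@@H](O1)CO[Si](c1ccccc1)(c1ccccc1)C(C)(C)C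
F6 | step 7 | 5-O-(tert-butyldiphenylsilyl)-3-deoxy-2-O-(4-methoxybenzyl)-3-C-(propan-2-yl)-L-lyxofuranose (anomer mixture) | OC1[C@H](OCc2ccc(OC)cc2)[C@H](C(C)C)[C@@H](O1)CO[Si](c1ccccc1)(c1ccccc1)C(C)(C)C
F7 | step 7 | (2R,3R,4S)-1-[(tert-butyldiphenylsilyl)oxy]-4-[(4-methoxyphenyl)methoxy]-3-(propan-2-yl)hex-5-en-2-ol | C=C[C@H](OCc1ccc(OC)cc1)[C@H](C(C)C)[C@@H](O)CO[Si](c1ccccc1)(c1ccccc1)C(C)(C)C
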